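The choice between delta and gamma is made at their plateaus, so the first step is to sort out which given numbers need care.

in all of them: substrate 0.028 M

|  | partner | catalyst | remark | time |
|---|---|---|---|---|
| south-west | 0.14 M | 2.5 mM | run made earlier |  |
| north | 0.14 M | 4.8 mM | run made earlier |  |
| east | 0.11 M | 4.2 mM | run made earlier |  |
| delta | 0.0500 M | 6.0 mM |  | 8.0 min |
| gamma | 0.140 M | 4.2 mM |  | 2.5 min |

| run | time / s | product / % |
|---|---|---|
| south-west | 10.0 | 6.6 |
| south-west | 15.0 | 8.0 |
| south-west | 25.0 | 9.4 |
| south-west | 40.0 | 11.9 |
| south-west | 60.0 | 12.1 |
| south-west | 80.0 | 12.6 |
| north | 10.0 | 10.1 |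
| north | 15.0 | 12.5 |
| north | 25.0 | 16.6 |
| north | 50.0 | 21.8 |
| north | 80.0 | 23.1 |
| east | 10.0 | 7.5 |
| east | 12.0 | 8.8 |
| east | 20.0 | 9.4 |
| east | 40.0 | 14.3 |
| east | 80.0 | 17.0 |

(scatter of a reading: 1 percentage point)

- which of the two ends with the higher amount of product, in percent of the substrate charged ("neither" if they lie within 2 percentage points) (delta / gamma / neither)
- product at the end, in percent of the substrate charged, delta
- product at the end, in percent of the substrate charged, gamma



Time needs little care. North gains 1.3 percentage points from 50.0 s to 80.0 s, and gamma's 2.5 min and delta's 8.0 min both lie beyond that last reading. Substrate stands at 0.028 M in delta, gamma and the runs alike. Catalyst counts: from south-west to north it rises by a factor of 1.92, and the last reading by 1.83. Partner counts as well: east, with 0.11 M against north's 0.14 M, ends at 17.0 %.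

So the number to know well joins those two. North gives 391 /M² for the reach g, the logarithm of substrate charged over substrate left at the plateau, divided by catalyst charge times partner charge. South-west reads 385 /M² and east 403 /M², close to north's reading. Turned round, g gives gamma 20.5 % and delta 11.1 %.

The forecast names gamma, with 20.5 % for gamma and 12 % for delta. It holds that “the catalyst appears to die after a limited number of turnovers”. Its gamma matches the reckoning here, and its delta is higher.

    partner → decomposed reagent (k = 0.0420 /s)
    substrate + partner + catalyst → catalyst + product (k = 18.0 /M²/s)

Gamma ends at 21.4 % and delta at 11.3 %, so gamma leads, as forecast. At the start of gamma, partner goes to decomposed reagent 20 times as fast as into product. By 2.50 min partner, the limiting reagent, stands at 0.142 % of its charge, and catalyst at 100 %. With its other charges and its time held, delta's answer has moved by 5 points at 0.0740 M of partner. With 0.24 M of partner in gamma's recipe, g gives 32.6 %, and that neighbour flask gives 33.9 %.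

The numbers in the tables stem from a simulated flask with constants of no real substance; the scatter is artificial.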